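**Retrosynthetic overview**

1. The C1–O21 lactone is opened to seco acid 34; the (15Z)-alkene comes from semi-hydrogenation of alkyne 31; the C16–C17 bond comes from asymmetric zinc alkynylation of (E)-β-chloro enal 30 with tricyclic alkyne 24.
2. Enabling feature: ring B (N, C23, C2, C3, C4, C5, with the C1 ester on C2) is a 1,2,5,6-tetrahydronicotinate. At its 1,2-dihydropyridine level (23) C5 is an enamine carbon, so its exocyclic neighbour C6 is a nucleophilic picoline-type methyl lying 1,5 to C7 across N–C9–C8. C5–H then comes from hydride.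
3. Key disconnection C6–C7 (ring A): from amino ketone 20, ring B forms by amine–ketone cyclodehydration (N–C5) and, in the same flask, ring A forms by C-alkylation of C6 with the C7 chloride. 20 comes from amine 13 and Morita–Baylis–Hillman bromide 18.
4. Amine 13 (C9/C13/C14 triad) comes from the phenylglycinol-derived N,O-acetal lactam 3: N-acyliminium allylation sets C9, convex-face methylation sets C14, the lactam carbonyl C15 becomes the alkyne, and the allyl group is cut back to C8–C7–Cl.
5. Ring order: cyclopentane (from 1) → temporary oxazolidine/γ-lactam (removed) → ring B → ring A → 15-membered lactone.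

Key step: step 16

Remark 1 (locants): carbons are numbered along the chain of the target, C1 (lactone C=O) to C21 (OCH2), C22 = methyl on C14, C23 = NCH2; ring A = N, C5–C9; ring B = N, C23, C2–C5. The CIP descriptors at C14 and C17 change between alkyne and alkene stages without any change of geometry (14R/17S in the alkynes correspond to 14S/17R in the target).

Remark 2 (assumption): the zinc–(R,R)-ProPhenol catalyst is taken to deliver the alkynyl group to the Re face of enal 30; if a model reaction shows the opposite sense, the (S,S)-ligand is used.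

**Route**

Step 1
Reactants: 1 2-(2-oxocyclopentyl)acetic acid (racemic); 2 (R)-2-amino-2-phenylethanol
Product: 3 tricyclic N,O-acetal lactam (oxazolidine fused to hexahydrocyclopenta[b]pyrrol-2-one; N,O-acetal carbon C9 S, ring-fusion carbon C13 R, phenyl-bearing carbon R, phenyl cis to C10)
Conditions: toluene, reflux, Dean–Stark
Reagents that add atoms: none
Why: Amino alcohol–keto acid cyclocondensation; the α-centre of the keto acid (C13) epimerises through the enamine, so the cis-fused lactam with the angular cyclopentane carbon cis to phenyl should accumulate (dynamic resolution), fixing C13 and C9 from the phenylglycinol centre.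

Step 2
Reactants: 3 tricyclic N,O-acetal lactam
Product: 4 (3aR,6aS)-1-[(1R)-2-hydroxy-1-phenylethyl]-6a-(prop-2-en-1-yl)hexahydrocyclopenta[b]pyrrol-2(1H)-one
Conditions: allylSiMe3, TiCl4, CH2Cl2, −78 → 23 °C
Reagents that add atoms: allyltrimethylsilane C=CC[Si](C)(C)C
Why: Lewis-acid opening of the N,O-acetal gives a cis-fused bicyclic N-acyliminium ion that the allylsilane attacks on its convex face, cis to H13 (Hosomi–Sakurai-type allylation), so allyl replaces oxygen with retention and C9 is set (S) with nitrogen cis to the C13–C14 bond.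

Step 3
Reactants: 4 N-(2-hydroxy-1-phenylethyl) lactam
Product: 5 (3aR,6aS)-6a-(prop-2-en-1-yl)hexahydrocyclopenta[b]pyrrol-2(1H)-one
Conditions: Na, NH3 (l), THF, EtOH, −78 °C
Reagents that add atoms: none
Why: Dissolving-metal (Birch-type) cleavage of the benzylic C–N bond; the isolated alkene and the lactam are inert.

Step 4
Reactants: 5 N–H lactam
Product: 6 tert-butyl (3aR,6aS)-2-oxo-6a-(prop-2-en-1-yl)hexahydrocyclopenta[b]pyrrole-1(2H)-carboxylate
Conditions: Boc2O, DMAP, Et3N, MeCN, 23 °C
Reagents that add atoms: di-tert-butyl dicarbonate CC(C)(C)OC(=O)OC(=O)OC(C)(C)C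
Why: DMAP-catalysed N-acylation of the lactam; the carbamate activates it for enolate alkylation and for partial reduction.

Step 5
Reactants: 6 N-Boc lactam
Product: 7 tert-butyl (3R,3aR,6aS)-3-methyl-2-oxo-6a-(prop-2-en-1-yl)hexahydrocyclopenta[b]pyrrole-1(2H)-carboxylate
Conditions: LiHMDS, THF, −78 °C; MeI
Reagents that add atoms: iodomethane CI
Why: Lactam enolate alkylation; methyl iodide approaches the cis-fused bicyclic enolate on its convex face, anti to the vicinal cyclopentane carbon C12 and cis to H13, which sets C14.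

Step 6
Reactants: 7 methylated N-Boc lactam
Product: 8 tert-butyl (3R,3aR,6aS)-2-hydroxy-3-methyl-6a-(prop-2-en-1-yl)hexahydrocyclopenta[b]pyrrole-1(2H)-carboxylate (mixture at the hemiaminal carbon)
Conditions: LiBHEt3, THF, −78 °C
Reagents that add atoms: none
Why: Partial reduction of the carbamate-activated lactam stops at the tetrahedral N-Boc hemiaminal at low temperature.

Step 7
Reactants: 8 N-Boc hemiaminal
Product: 9 tert-butyl N-[(1S,2R)-2-[(2R)-but-3-yn-2-yl]-1-(prop-2-en-1-yl)cyclopentyl]carbamate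
Conditions: dimethyl (1-diazo-2-oxopropyl)phosphonate, K2CO3, MeOH, 0 → 23 °C
Reagents that add atoms: dimethyl (1-diazo-2-oxopropyl)phosphonate CC(=O)C(=[N+]=[N-])P(=O)(OC)OC
Why: Ohira–Bestmann (Seyferth–Gilbert) homologation of the ring-opened aldehyde tautomer of the hemiaminal; the mild carbonate base should leave the α-centre C14 intact.

Step 8
Reactants: 9 Boc-amino allyl alkyne
Product: 11 tert-butyl N-[(1S,2R)-2-[(2R)-but-3-yn-2-yl]-1-(2-hydroxyethyl)cyclopentyl]carbamate, via aldehyde 10 (not isolated)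
Conditions: OsO4 (cat.), NaIO4, 2,6-lutidine, dioxane/H2O, 23 °C; extraction; NaBH4, MeOH, 0 °C
Reagents that add atoms: sodium periodate [Na+].[O-]I(=O)(=O)=O
Why: Lemieux–Johnson cleavage of the monosubstituted alkene (the alkyne is inert to OsO4) followed by borohydride reduction cuts the allyl group back to the C8–C7 unit.

Step 9
Reactants: 11 primary alcohol
Product: 12 tert-butyl N-[(1S,2R)-2-[(2R)-but-3-yn-2-yl]-1-(2-chloroethyl)cyclopentyl]carbamate
Conditions: PPh3, N-chlorosuccinimide, CH2Cl2, 0 → 23 °C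
Reagents that add atoms: N-chlorosuccinimide O=C1CCC(=O)N1Cl
Why: Appel-type chlorination of the primary alcohol under neutral conditions installs the C7 leaving group.

Step 10
Reactants: 12 Boc-amino chloride
Product: 13 (1S,2R)-2-[(2R)-but-3-yn-2-yl]-1-(2-chloroethyl)cyclopentan-1-aminium trifluoroacetate
Conditions: CF3CO2H, CH2Cl2, 0 °C; evaporation
Reagents that add atoms: trifluoroacetic acid OC(=O)C(F)(F)F
Why: Acidolysis of the tert-butyl carbamate; the amine is kept as its salt so that it cannot displace the γ-chloride.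

Step 11
Reactants: 14 ethyl 2-(2-methyl-1,3-dioxolan-2-yl)acetate
Product: 15 2-(2-methyl-1,3-dioxolan-2-yl)acetaldehyde
Conditions: DIBAL-H, CH2Cl2, −78 °C
Reagents that add atoms: none
Why: Low-temperature DIBAL-H reduction of the ester stops at the aldehyde through the stable tetrahedral aluminate.

Step 12
Reactants: 15 ketal aldehyde; 16 methyl acrylate
Product: 17 methyl 3-hydroxy-2-methylidene-4-(2-methyl-1,3-dioxolan-2-yl)butanoate (racemic)
Conditions: DABCO, MeOH, 23 °C
Reagents that add atoms: none
Why: Morita–Baylis–Hillman reaction of an aliphatic aldehyde with the acrylate.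

Step 13
Reactants: 17 Morita–Baylis–Hillman alcohol
Product: 18 methyl (2Z)-2-(bromomethyl)-4-(2-methyl-1,3-dioxolan-2-yl)but-2-enoate
Conditions: N-bromosuccinimide, Me2S, CH2Cl2, 0 → 23 °C
Reagents that add atoms: N-bromosuccinimide O=C1CCC(=O)N1Br
Why: Bromosulfonium activation and SN2′ attack of bromide give the thermodynamically preferred trisubstituted allyl bromide with CH2Br cis to the C4 methylene, the geometry ring B needs; the neutral conditions spare the ketal.

Step 14
Reactants: 13 aminium trifluoroacetate; 18 allyl bromide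
Product: 19 methyl (2E)-2-({[(1S,2R)-2-[(2R)-but-3-yn-2-yl]-1-(2-chloroethyl)cyclopentyl]amino}methyl)-4-(2-methyl-1,3-dioxolan-2-yl)but-2-enoate
Conditions: K2CO3, MeCN, 0 → 23 °C
Reagents that add atoms: none
Why: SN2 N-alkylation of the hindered α-tertiary primary amine by the reactive primary allylic bromide (N–C23); hindrance at nitrogen suppresses a second alkylation, and the allylic bromide reacts far faster than the γ-chloride.

Step 15
Reactants: 19 amino ketal
Product: 20 methyl (2E)-2-({[(1S,2R)-2-[(2R)-but-3-yn-2-yl]-1-(2-chloroethyl)cyclopentyl]amino}methyl)-5-oxohex-2-enoate hydrochloride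
Conditions: 2 M HCl, THF, 23 °C; evaporation
Reagents that add atoms: water O; hydrogen chloride Cl
Why: Acid hydrolysis of the dioxolane; protonation of the amine prevents premature condensation and N-alkylation, so the amino ketone is stored as its salt.

Step 16
Reactants: 20 amino ketone hydrochloride
Product: 23 methyl (1S,2R)-2-[(2R)-but-3-yn-2-yl]-1',2',3',6'-tetrahydrospiro[cyclopentane-1,4'-quinolizine]-7'-carboxylate, via dihydropyridine chloride 21 (not isolated), via dihydropyridine iodide 22 (not isolated)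
Conditions: i-Pr2NEt, PivOH (cat.), 4 Å MS, MeCN, 45 °C; then NaI (cat.), 80 °C
Reagents that add atoms: none
Why: Proposed new method: Neutralisation frees the secondary amine, which adds to the C5 ketone (6-exo-trig) and dehydrates to 1,2-dihydropyridine 21 (ring B, N–C5); through its C4-protonated iminium, 21 equilibrates with the exocyclic enamine (C5=C6H2), and after Finkelstein exchange to 22 the enamine carbon C6 displaces iodide at C7 in a 6-(enolendo)-exo-tet SN2 step that closes ring A, the ring-fusion iminium then losing H4 to the base to give 23. The closest known reaction types are the Stork enamine C-alkylation (annulation of cyclic enamines with ω-halides) and the C-alkylation of 2-picolinium anhydrobases, of which 21 is the 1,2-dihydro analogue. No stereocentre is created and none is touched, because the N–C9 bond is never broken and C13 and C14 are remote from any acidic position. The step needs C6 to react in preference to the electronically favoured ring carbons C4 and C2 and to nitrogen: attack by C4 or C2 would place the developing N=C5 iminium at the bridgehead of an azabicyclo[3.3.1]nonane with the nitrogen lone pair twisted out of conjugation, and the vinylogous-carbamate nitrogen could only form an azetidinium, so C6 is the only nucleophilic atom the N–C9–C8–C7 tether can reach. Allylic strain between the quaternary C9 and the C6 methyl in 21 raises the ground state, holds C7 over C6 and is released on cyclisation; the amine is unmasked only in the presence of the ketone so that condensation should outrun azetidine formation.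

Step 17
Reactants: 23 tricyclic dienamine ester
Product: 24 methyl (1S,2R,9a'R)-2-[(2R)-but-3-yn-2-yl]-1',2',3',6',9',9a'-hexahydrospiro[cyclopentane-1,4'-quinolizine]-7'-carboxylate
Conditions: NaBH(OAc)3, AcOH, CH2Cl2, 0 → 23 °C
Reagents that add atoms: none
Why: Acid-mediated borohydride reduction of a 1,2-dihydropyridine to the 1,2,5,6-tetrahydropyridine: protonation at C4 gives the ring-fusion iminium N=C5, and hydride should add axially on ring A through the half-chair with C13 pseudo-equatorial, syn to the axial C10 methylene, which sets C5 (R) with C4 cis to C13 and leaves the conjugated ester untouched.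

Step 18
Reactants: 25 tert-butyl(but-3-yn-1-yloxy)dimethylsilane
Product: 26 methyl 5-{[tert-butyl(dimethyl)silyl]oxy}pent-2-ynoate
Conditions: n-BuLi, THF, −78 °C; ClCO2Me
Reagents that add atoms: methyl chloroformate COC(=O)Cl
Why: Acylation of the lithium acetylide with a chloroformate.

Step 19
Reactants: 26 ynoate
Product: 27 methyl (2E)-5-{[tert-butyl(dimethyl)silyl]oxy}-3-(tributylstannyl)pent-2-enoate
Conditions: Bu3SnLi (from Bu3SnH and LDA), CuBr·SMe2, THF/MeOH, −78 °C
Reagents that add atoms: tributyltin hydride CCCC[SnH](CCCC)CCCC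
Why: Kinetic syn-stannylcupration of the ynoate with in-situ protonation puts tin and hydrogen cis, so the ester ends cis to the C20 methylene and trans to tin.

Step 20
Reactants: 27 β-stannyl enoate
Product: 28 methyl (2E)-5-{[tert-butyl(dimethyl)silyl]oxy}-3-chloropent-2-enoate
Conditions: CuCl2, THF, 23 °C
Reagents that add atoms: CuCl2 Cl[Cu]Cl
Why: Chlorodestannylation of an alkenylstannane by CuCl2 proceeds with retention of alkene geometry, giving chlorine trans to the ester (the C18=C19 geometry of the target).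

Step 21
Reactants: 28 β-chloro enoate
Product: 29 (2E)-5-{[tert-butyl(dimethyl)silyl]oxy}-3-chloropent-2-en-1-ol
Conditions: DIBAL-H, CH2Cl2, −78 °C
Reagents that add atoms: none
Why: 1,2-Reduction of the enoate to the allylic alcohol without touching the vinyl chloride.

Step 22
Reactants: 29 allylic alcohol
Product: 30 (2E)-5-{[tert-butyl(dimethyl)silyl]oxy}-3-chloropent-2-enal
Conditions: MnO2, CH2Cl2, 23 °C
Reagents that add atoms: none
Why: Neutral allylic oxidation by MnO2 preserves the alkene geometry.

Step 23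
Reactants: 24 tricyclic alkyne ester; 30 β-chloro enal
Product: 31 methyl (1S,2R,9a'R)-2-[(2R,5S,6E)-9-{[tert-butyl(dimethyl)silyl]oxy}-7-chloro-5-hydroxynon-6-en-3-yn-2-yl]-1',2',3',6',9',9a'-hexahydrospiro[cyclopentane-1,4'-quinolizine]-7'-carboxylate
Conditions: (R,R)-ProPhenol (20 mol%), ZnMe2, Ph3PO, toluene, 23 °C then 4 °C
Reagents that add atoms: none
Why: Catalytic asymmetric alkynylation of an α,β-unsaturated aldehyde: the dinuclear zinc–ProPhenol complex delivers the zinc acetylide of 24 to the Re face of the enal and sets C17 (17S here, 17R after semi-hydrogenation); ZnMe2 tolerates the ester, vinyl chloride and tertiary amine.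

Step 24
Reactants: 31 propargylic alcohol
Product: 32 methyl (1S,2R,9a'R)-2-[(2S,3Z,5R,6E)-9-{[tert-butyl(dimethyl)silyl]oxy}-7-chloro-5-hydroxynona-3,6-dien-2-yl]-1',2',3',6',9',9a'-hexahydrospiro[cyclopentane-1,4'-quinolizine]-7'-carboxylate
Conditions: H2 (1 atm), Pd/CaCO3 poisoned with Pb(OAc)2, quinoline, EtOAc, 23 °C
Reagents that add atoms: none
Why: Lindlar semi-hydrogenation adds H2 syn to the alkyne and gives the (15Z)-alkene; the trisubstituted enoate and the vinyl chloride should be inert on the poisoned catalyst.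

Step 25
Reactants: 32 silyl ether methyl ester
Product: 34 (1S,2R,9a'R)-2-[(2S,3Z,5R,6E)-7-chloro-5,9-dihydroxynona-3,6-dien-2-yl]-1',2',3',6',9',9a'-hexahydrospiro[cyclopentane-1,4'-quinolizine]-7'-carboxylic acid, via diol ester 33 (not isolated)
Conditions: TBAF, THF, 23 °C; then LiOH, THF/MeOH/H2O, 23 °C; 1 M HCl to pH 6
Reagents that add atoms: lithium hydroxide [Li+].[OH-]
Why: Fluoride desilylation followed by saponification of the methyl ester, both under basic conditions that spare the doubly allylic C17 alcohol.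

Step 26
Reactants: 34 seco acid
Product: 36 target CNP0129639.4 (5R,9S,13R,14S,17R; 15Z,18E), via mixed anhydride 35 (not isolated)
Conditions: 2-methyl-6-nitrobenzoic anhydride, DMAP, CH2Cl2, 23 °C, slow addition, 1 mM
Reagents that add atoms: none
Why: Shiina macrolactonisation: under high dilution the mixed anhydride should be attacked by the unhindered primary C21 hydroxyl (15-membered ring) rather than the secondary C17 hydroxyl (11-membered ring), and the two cis-alkenes pre-fold the chain.

**Compound list**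

1 | 2-(2-oxocyclopentyl)acetic acid (racemic) | OC(=O)CC1CCCC1=O | starting material
2 | (R)-2-amino-2-phenylethanol | N[C@@H](CO)c1ccccc1 | starting material
3 | tricyclic N,O-acetal lactam (C9 S, C13 R, phenyl carbon R) | O=C1C[C@H]2CCC[C@]23OC[C@@H](c4ccccc4)N13 | intermediate
4 | (3aR,6aS)-1-[(1R)-2-hydroxy-1-phenylethyl]-6a-(prop-2-en-1-yl)hexahydrocyclopenta[b]pyrrol-2(1H)-one | O=C1C[C@H]2CCC[C@@]2(CC=C)N1[C@@H](CO)c1ccccc1 | intermediate
5 | (3aR,6aS)-6a-(prop-2-en-1-yl)hexahydrocyclopenta[b]pyrrol-2(1H)-one | O=C1C[C@H]2CCC[C@@]2(CC=C)N1 | intermediate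
6 | tert-butyl (3aR,6aS)-2-oxo-6a-(prop-2-en-1-yl)hexahydrocyclopenta[b]pyrrole-1(2H)-carboxylate | O=C1C[C@H]2CCC[C@@]2(CC=C)N1C(=O)OC(C)(C)C | intermediate
7 | tert-butyl (3R,3aR,6aS)-3-methyl-2-oxo-6a-(prop-2-en-1-yl)hexahydrocyclopenta[b]pyrrole-1(2H)-carboxylate | O=C1[C@H](C)[C@H]2CCC[C@@]2(CC=C)N1C(=O)OC(C)(C)C | intermediate
8 | tert-butyl (3R,3aR,6aS)-2-hydroxy-3-methyl-6a-(prop-2-en-1-yl)hexahydrocyclopenta[b]pyrrole-1(2H)-carboxylate | OC1[C@H](C)[C@H]2CCC[C@@]2(CC=C)N1C(=O)OC(C)(C)C | intermediate
9 | tert-butyl N-[(1S,2R)-2-[(2R)-but-3-yn-2-yl]-1-(prop-2-en-1-yl)cyclopentyl]carbamate | C#C[C@H](C)[C@H]1CCC[C@@]1(CC=C)NC(=O)OC(C)(C)C | intermediate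
10 | tert-butyl N-[(1S,2R)-2-[(2R)-but-3-yn-2-yl]-1-(2-oxoethyl)cyclopentyl]carbamate | C#C[C@H](C)[C@H]1CCC[C@@]1(CC=O)NC(=O)OC(C)(C)C | intermediate
11 | tert-butyl N-[(1S,2R)-2-[(2R)-but-3-yn-2-yl]-1-(2-hydroxyethyl)cyclopentyl]carbamate | C#C[C@H](C)[C@H]1CCC[C@@]1(CCO)NC(=O)OC(C)(C)C | intermediate
12 | tert-butyl N-[(1S,2R)-2-[(2R)-but-3-yn-2-yl]-1-(2-chloroethyl)cyclopentyl]carbamate | C#C[C@H](C)[C@H]1CCC[C@@]1(CCCl)NC(=O)OC(C)(C)C | intermediate
13 | (1S,2R)-2-[(2R)-but-3-yn-2-yl]-1-(2-chloroethyl)cyclopentan-1-aminium trifluoroacetate | C#C[C@H](C)[C@H]1CCC[C@@]1(CCCl)[NH3+].[O-]C(=O)C(F)(F)F | intermediate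
14 | ethyl 2-(2-methyl-1,3-dioxolan-2-yl)acetate | CCOC(=O)CC1(C)OCCO1 | starting material
15 | 2-(2-methyl-1,3-dioxolan-2-yl)acetaldehyde | O=CCC1(C)OCCO1 | intermediate
16 | methyl acrylate | C=CC(=O)OC | starting material
17 | methyl 3-hydroxy-2-methylidene-4-(2-methyl-1,3-dioxolan-2-yl)butanoate (racemic) | C=C(C(=O)OC)C(O)CC1(C)OCCO1 | intermediate
18 | methyl (2Z)-2-(bromomethyl)-4-(2-methyl-1,3-dioxolan-2-yl)but-2-enoate | COC(=O)/C(CBr)=C/CC1(C)OCCO1 | intermediate
19 | methyl (2E)-2-({[(1S,2R)-2-[(2R)-but-3-yn-2-yl]-1-(2-chloroethyl)cyclopentyl]amino}methyl)-4-(2-methyl-1,3-dioxolan-2-yl)but-2-enoate | C#C[C@H](C)[C@H]1CCC[C@@]1(CCCl)NC/C(C(=O)OC)=C\CC1(C)OCCO1 | intermediate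
20 | methyl (2E)-2-({[(1S,2R)-2-[(2R)-but-3-yn-2-yl]-1-(2-chloroethyl)cyclopentyl]amino}methyl)-5-oxohex-2-enoate hydrochloride | C#C[C@H](C)[C@H]1CCC[C@@]1(CCCl)[NH2+]C/C(C(=O)OC)=C\CC(C)=O.[Cl-] | intermediate
21 | methyl 1-[(1S,2R)-2-[(2R)-but-3-yn-2-yl]-1-(2-chloroethyl)cyclopentyl]-6-methyl-1,2-dihydropyridine-3-carboxylate | C#C[C@H](C)[C@H]1CCC[C@@]1(CCCl)N1CC(C(=O)OC)=CC=C1C | intermediate
22 | methyl 1-[(1S,2R)-2-[(2R)-but-3-yn-2-yl]-1-(2-iodoethyl)cyclopentyl]-6-methyl-1,2-dihydropyridine-3-carboxylate | C#C[C@H](C)[C@H]1CCC[C@@]1(CCI)N1CC(C(=O)OC)=CC=C1C | intermediate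
23 | methyl (1S,2R)-2-[(2R)-but-3-yn-2-yl]-1',2',3',6'-tetrahydrospiro[cyclopentane-1,4'-quinolizine]-7'-carboxylate | C#C[C@H](C)[C@H]1CCC[C@]12CCCC3=CC=C(C(=O)OC)CN23 | intermediate
24 | methyl (1S,2R,9a'R)-2-[(2R)-but-3-yn-2-yl]-1',2',3',6',9',9a'-hexahydrospiro[cyclopentane-1,4'-quinolizine]-7'-carboxylate | C#C[C@H](C)[C@H]1CCC[C@]12CCC[C@@H]3CC=C(C(=O)OC)CN23 | intermediate
25 | tert-butyl(but-3-yn-1-yloxy)dimethylsilane | C#CCCO[Si](C)(C)C(C)(C)C | starting material
26 | methyl 5-{[tert-butyl(dimethyl)silyl]oxy}pent-2-ynoate | COC(=O)C#CCCO[Si](C)(C)C(C)(C)C | intermediate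
27 | methyl (2E)-5-{[tert-butyl(dimethyl)silyl]oxy}-3-(tributylstannyl)pent-2-enoate | COC(=O)/C=C(/[Sn](CCCC)(CCCC)CCCC)CCO[Si](C)(C)C(C)(C)C | intermediate
28 | methyl (2E)-5-{[tert-butyl(dimethyl)silyl]oxy}-3-chloropent-2-enoate | COC(=O)/C=C(/Cl)CCO[Si](C)(C)C(C)(C)C | intermediate
29 | (2E)-5-{[tert-butyl(dimethyl)silyl]oxy}-3-chloropent-2-en-1-ol | OC/C=C(/Cl)CCO[Si](C)(C)C(C)(C)C | intermediate
30 | (2E)-5-{[tert-butyl(dimethyl)silyl]oxy}-3-chloropent-2-enal | O=C/C=C(/Cl)CCO[Si](C)(C)C(C)(C)C | intermediate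
31 | methyl (1S,2R,9a'R)-2-[(2R,5S,6E)-9-{[tert-butyl(dimethyl)silyl]oxy}-7-chloro-5-hydroxynon-6-en-3-yn-2-yl]-1',2',3',6',9',9a'-hexahydrospiro[cyclopentane-1,4'-quinolizine]-7'-carboxylate | C[C@@H](C#C[C@@H](O)/C=C(/Cl)CCO[Si](C)(C)C(C)(C)C)[C@H]1CCC[C@]12CCC[C@@H]3CC=C(C(=O)OC)CN23 | intermediate
32 | methyl (1S,2R,9a'R)-2-[(2S,3Z,5R,6E)-9-{[tert-butyl(dimethyl)silyl]oxy}-7-chloro-5-hydroxynona-3,6-dien-2-yl]-1',2',3',6',9',9a'-hexahydrospiro[cyclopentane-1,4'-quinolizine]-7'-carboxylate | C[C@@H](/C=C\[C@@H](O)/C=C(/Cl)CCO[Si](C)(C)C(C)(C)C)[C@H]1CCC[C@]12CCC[C@@H]3CC=C(C(=O)OC)CN23 | intermediate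
33 | methyl (1S,2R,9a'R)-2-[(2S,3Z,5R,6E)-7-chloro-5,9-dihydroxynona-3,6-dien-2-yl]-1',2',3',6',9',9a'-hexahydrospiro[cyclopentane-1,4'-quinolizine]-7'-carboxylate | C[C@@H](/C=C\[C@@H](O)/C=C(/Cl)CCO)[C@H]1CCC[C@]12CCC[C@@H]3CC=C(C(=O)OC)CN23 | intermediate
34 | (1S,2R,9a'R)-2-[(2S,3Z,5R,6E)-7-chloro-5,9-dihydroxynona-3,6-dien-2-yl]-1',2',3',6',9',9a'-hexahydrospiro[cyclopentane-1,4'-quinolizine]-7'-carboxylic acid | C[C@@H](/C=C\[C@@H](O)/C=C(/Cl)CCO)[C@H]1CCC[C@]12CCC[C@@H]3CC=C(C(=O)O)CN23 | intermediate
35 | mixed anhydride of 34 with 2-methyl-6-nitrobenzoic acid | C[C@@H](/C=C\[C@@H](O)/C=C(/Cl)CCO)[C@H]1CCC[C@]12CCC[C@@H]3CC=C(C(=O)OC(=O)c4c(C)cccc4[N+](=O)[O-])CN23 | intermediate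
36 | CNP0129639.4, (5R,9S,13R,14S,17R,15Z,18E)-macrolactone | C[C@H]1/C=C\[C@@H](O)/C=C(/Cl)CCOC(=O)C2=CC[C@H]3CCC[C@]4(CCC[C@H]14)N3C2 | target

**Step count and risks**

Total step count: 26. Longest linear sequence: 18 steps (steps 1–10, 14–17, 23–26).

Steps most likely to fail:

Step 16 (key step). The exocyclic enamine may be too scarcely populated for C-alkylation to compete. The freed amine could then N-alkylate at C7 (azetidine) before or instead of condensing, or the dihydropyridine could oxidise in air. The fallback uses known reactions only and closes ring A through the same C6–C7 bond. It sets out from 13. The free base (aq. NaHCO3) is condensed with acetone over 4 Å MS to the N-isopropylidene imine F1. LDA (2.2 equiv, the first on the alkyne) in THF at −78 → 0 °C forms the metalloenamine, which displaces the C7 chloride (Stork-type metalloenamine alkylation) to give the spiro 2-methyl cyclic imine F2. Heating F2 with methyl 3-(dimethylamino)-2-formylprop-2-enoate in AcOH builds ring B as a pyridinium ring (nicotinate synthesis from an enamine and a vinylogous formamide; only the methyl-side enamine can aromatise) and gives the quinolizinium acetate F3. NaBH4 in MeOH at 0 °C reduces F3 through 23, formed in the flask, to 24, where the route is rejoined.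

Step 17. Hydride delivery to the ring-fusion iminium may show poor facial selectivity, because allylic strain between C23 and C13 could favour the half-chair with C13 pseudo-axial and lead to the C5 epimer. The fallback sets C5 on an N–H imine, where no N-substituent biases the half-chair, and builds ring B afterwards. It sets out from 13. The free base is condensed with 4,4-dimethoxybutan-2-one to the ketimine F4. LDA (2.2 equiv) deprotonates the methyl group kinetically, and the metalloenamine cyclises onto C7 to the cyclic ketimine F5. NaBH4 in MeOH at −20 °C adds hydride axially to give the piperidine F6 with the C5 substituent equatorial and cis to C13. Conjugate addition of the N–H to methyl 2-(dimethoxyphosphoryl)acrylate gives the phosphonate F7. Aqueous HCl in THF liberates the aldehyde F8, and K2CO3 in MeCN closes ring B by intramolecular Horner–Wadsworth–Emmons olefination, which comes back to the route at 24.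

Step 23. The Lewis-basic amine of 24 may bind zinc and erode catalyst control, giving low facial selectivity at C17 or slow addition. The fallback replaces catalytic alkynylation by oxidation and reagent-controlled reduction. It sets out from 24 and 30. ZnMe2-mediated addition without ligand gives 31 together with its C17 epimer F9. MnO2 in CH2Cl2 oxidises the mixture to the ynone F10. (S)-2-Methyl-CBS-oxazaborolidine with catecholborane in toluene at −78 °C reduces F10, with the alkynyl group as the small substituent, and comes back to the route at 31.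

Further compounds
F1 | step 16 | N-isopropylidene imine of the amine of 13 | C#C[C@H](C)[C@H]1CCC[C@@]1(CCCl)N=C(C)C
F2 | step 16 | spiro 2-methyl cyclic imine (ring A closed, C4 as methyl) | C#C[C@H](C)[C@H]1CCC[C@]12CCCC(C)=N2
F3 | step 16 | quinolizinium acetate (ring B aromatic, methyl ester on C2) | C#C[C@H](C)[C@H]1CCC[C@]12CCCc3ccc(C(=O)OC)c[n+]23.CC(=O)[O-]
F4 | step 17 | ketimine of the amine of 13 with 4,4-dimethoxybutan-2-one | C#C[C@H](C)[C@H]1CCC[C@@]1(CCCl)N=C(C)CC(OC)OC
F5 | step 17 | spiro cyclic ketimine bearing the 2,2-dimethoxyethyl group on C5 | C#C[C@H](C)[C@H]1CCC[C@]12CCCC(CC(OC)OC)=N2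
F6 | step 17 | (5R)-piperidine with 2,2-dimethoxyethyl on C5 | C#C[C@H](C)[C@H]1CCC[C@]12CCC[C@H](CC(OC)OC)N2
F7 | step 17 | N-[2-(dimethoxyphosphoryl)-2-(methoxycarbonyl)ethyl] piperidine acetal | C#C[C@H](C)[C@H]1CCC[C@]12CCC[C@H](CC(OC)OC)N2CC(C(=O)OC)P(=O)(OC)OC
F8 | step 17 | phosphonate aldehyde (C3 formyl) | C#C[C@H](C)[C@H]1CCC[C@]12CCC[C@H](CC=O)N2CC(C(=O)OC)P(=O)(OC)OC
F9 | step 23 | C17 epimer of 31 | C[C@@H](C#C[C@H](O)/C=C(/Cl)CCO[Si](C)(C)C(C)(C)C)[C@H]1CCC[C@]12CCC[C@@H]3CC=C(C(=O)OC)CN23
F10 | step 23 | C17 ynone | C[C@@H](C#CC(=O)/C=C(/Cl)CCO[Si](C)(C)C(C)(C)C)[C@H]1CCC[C@]12CCC[C@@H]3CC=C(C(=O)OC)CN23
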